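## The problem

Target 17, 2,2′-dimethyl-5,5′-bis[(2S)-6-methylhept-5-en-2-yl]biphenyl-4,4′-diol, is a C2-symmetric dimer of a bisabolane-type phenol. Numbering each benzene ring (ring A and ring B) from the side-chain carbon, C1 carries the (S)-6-methylhept-5-en-2-yl chain, C2 a hydrogen, C3 the biaryl bond to C3′, C4 a methyl, C5 a hydrogen and C6 the hydroxyl. The only stereogenic elements are the two benzylic carbons: with one methyl and one hydrogen ortho to the axis on each ring, rotation about C3–C3′ is fast and no axial element needs control. The two stereocentres lie on opposite sides of the biaryl and cannot influence one another, so each must be bought or set on its own. Because the molecule is built from two like halves, any wrong enantiomer ends up in a meso-type diastereomer that will be hard to remove. The fragile features are the two trisubstituted alkenes (acids cyclise them onto the phenol or arene; electrophilic halogen and hydrogenation catalysts attack them), the electron-rich 4,4′-biphenol (oxidation to a diphenoquinone) and the tertiary benzylic C–H bonds. The enabling feature is that C2, C3, C4 and C5 of each ring are the four carbons of a 2,3-disubstituted buta-1,3-diene. Since C3 and C3′ are bonded, the two dienes with their methyls form one cross-conjugated C10 tetraene, while C1 and C6 are the two carbons of an alkyne whose propargylic carbon is the stereocentre and whose other terminus can carry boron in place of oxygen.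

## Retrosynthesis

**17 to 16.** The two C6–O bonds are traced back to C–B bonds in the bis(pinacol boronate) 16. A methyl ether at this position would need a final demethylation that endangers the alkenes. A boronate is the group with which the ring-forming chemistry is established, and it is exchanged for hydroxyl under mild conditions. The skeleton is unchanged, but no protecting group is needed anywhere. The forward step must oxidise two aryl C–B bonds without touching the alkenes or over-oxidising the biphenol.

**16 to 15.** No skeletal bond is cut; one hydrogen is returned to C2 and C5 of each ring. This exposes two cyclohexa-1,4-dienes in 15, the retron of a diene–alkyne [4+2] union. The forward step is a dehydrogenation that must prefer the doubly allylic ring methylenes over the side-chain allylic and tertiary C–H bonds.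

**15 to 13 and two molecules of 9.** The C1–C2 and C5–C6 bonds of both rings are cut, four C–C bonds in all. Cutting C3–C3′ instead would call for a para,para-selective dimerisation of a monomeric phenol, or for its halogenation beside a reactive alkene. Cutting at the benzylic carbon leaves the stereocentre to be created on a preformed biaryl. The chosen cut takes a C42 intermediate back to the C10 tetraene 13 and the C16 alkynylboronate 9. It is fully convergent, closes both rings and leaves the stereocentres as spectators. The forward reaction must be regioselective (boron-bearing carbon to the methylene beside C4) and must choose the outer dienes of 13 over the inner one.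

**13 to 10 and two molecules of 11.** The two bonds between the central butadiene-2,3-diyl unit and the isopropenyl groups are cut. This leads to 1,4-dichlorobut-2-yne 10 and isopropenylmagnesium bromide 11, both commercial. Oxidative dimerisation of a metallated methylbutadiene would need a less accessible halodiene. The forward reaction is two consecutive SN2′ substitutions, the second on an allenic chloride.

**9 to 5 and 6.** The C(sp)–B bond is cut, giving terminal alkyne 5 and the commercial borate 6. The forward step is an acetylide borylation with non-aqueous work-up, since alkynylboronates are hydrolytically labile.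

**5 to 2 to 1.** No C–C bond is cut: the alkyne carbons of 5 are C1 and C2 of (S)-citronellal 1, reached through gem-dibromide 2. One-carbon homologations of the aldehyde would place the methyl-bearing centre one atom too far from the alkyne, or would first require degradation to an epimerisable α-chiral aldehyde. The forward steps must dibrominate the carbonyl carbon beside a trisubstituted alkene and eliminate twice without propargyl–allenyl isomerisation.

## Roads not taken

**Alternative 1:** The cut is at the bond between each benzylic carbon and its vinyl carbon, made on the preformed biaryl 4,4′-dimethoxy-2,2′-dimethyl-5,5′-divinylbiphenyl A2. The forward key step is a twofold asymmetric hydrovinylation of A2 with ethylene under a chiral cationic nickel hydride, giving the bis(but-3-en-2-yl)biaryl A1 with both stereocentres.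
- Merits: the arene pattern and the biaryl bond are fixed from the start. The key step has close precedent on vinylarenes. The route is about as short as the chosen one: the vinyl groups of A1 only need hydroboration and coupling with an isobutenyl electrophile, then demethylation.
- Weak points: each vinyl group of A2 sits ortho to a methoxy group, which may slow or misdirect the cationic nickel. Isomerisation of the 3-arylbutene units of A1 into conjugation would erase the stereocentres. Two inductions must both be near perfect, since each miss gives the meso-type diastereomer. A purpose-made chiral ligand, O-methyl protection and a final double demethylation that avoids acid are required.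
- Comparison: on precedent this road is safer than the chosen one and no longer. The chosen plan sets against it that both stereocentres are bought, the complete side chain arrives in the ring-forming step, and there is no protecting group or ligand synthesis. Its price is an untested key step, which is backed below by a fallback in known chemistry.

**Alternative 2:** The cut is at the aryl C1–benzylic carbon bond, traced back to an O-allyl bond in the bis(allyl aryl ether) A4. A4 must be (S)-configured at both carbinol carbons, so that suprafacial transfer through the chair gives (S) in the product. The forward key step is a twofold thermal aromatic Claisen rearrangement with 1,3-chirality transfer, giving the bis(pentenyl)biphenol A3.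
- Merits: the stereocentre is set under substrate control without a metal. The phenols are liberated directly. The required ortho position (para to the ring methyl) is favoured, because the other one is flanked by that methyl.
- Weak points: A4 needs an enantiopure secondary allylic alcohol, etherified onto a biphenol with clean inversion and no SN2′ scrambling. The reaction is hot, and leakage through the boat or axial-substituent pathway counts twice. The pentenyl arm of A3 carries the wrong functionality: both arms must be hydrogenated and debenzylated, oxidised and olefinated, probably with phenol protection.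
- Comparison: it is more secure than the chosen plan in ring substitution and in the nature of its key step. It is roughly twice as long and depends on protecting groups, which the chosen plan avoids.

**Alternative 3:** The cut is at each benzylic C–CH3 bond. The forward key step is a twofold copper-catalysed asymmetric conjugate methylation of the bis-enethioate A6 under a chiral bisphosphine, giving the bis-thioester A5.
- Merits: the reaction class is robust and cheap, with well-understood catalyst control. The arene is again fixed by construction.
- Weak points: β-aryl enethioates with an ortho methoxy group, as in A6, are the less reactive and less selective members of the class. Two inductions must succeed together. Each thioester arm of A5 must be reduced, activated and coupled with an isobutenyl nucleophile before demethylation, four further operations.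
- Comparison: its key step is better precedented than that of the chosen plan. The chosen plan is shorter, needs no induction and no protecting group, and does not rebuild the side chain.

Key step: step 5

Assumption: commercial (S)-(−)-citronellal is used at the highest enantiomeric purity available; since both stereocentres come from it, its optical purity fixes the proportion of meso-type (R,S) diastereomer in 17.

## Route

**Step 1**
Reactants: 1 (S)-citronellal [(3S)-3,7-dimethyloct-6-enal]
Product: 2 (6S)-8,8-dibromo-2,6-dimethyloct-2-ene
Conditions: (PhO)3P (1.2 equiv), Br2 (1.1 equiv), Et3N (1.3 equiv), CH2Cl2, −78 °C to rt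
Reagents that add atoms: bromine, BrBr
Why: Appel-type deoxygenative gem-dibromination of an aldehyde by the preformed triphenyl phosphite–bromine adduct; bromine is bound to phosphorus before 1 is added, so the trisubstituted alkene should be spared, Et3N buffers HBr against carbonyl-ene cyclisation, and the β-stereocentre is not involved. Any 1-bromoalkene formed by HBr loss is a competent substrate for step 2.

**Step 2**
Reactants: 2 (6S)-8,8-dibromo-2,6-dimethyloct-2-ene
Product: 5 (3S)-3,7-dimethyloct-6-en-1-yne, via 1-bromoalkene 3 (not isolated), via sodium acetylide 4 (not isolated)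
Conditions: NaNH2 (3.5 equiv), liq. NH3/THF, −33 °C; then NH4Cl
Reagents that add atoms: none
Why: Twofold E2 dehydrobromination of a 1,1-dibromoalkane, the classical gem-dihalide-to-alkyne elimination, with no change in carbon count, so the former C3 of citronellal becomes propargylic. The third equivalent of amide stores the product as acetylide 4, which cannot undergo propargyl–allenyl isomerisation, so the stereocentre should keep its configuration.

**Step 3**
Reactants: 5 (3S)-3,7-dimethyloct-6-en-1-yne; 6 2-isopropoxy-4,4,5,5-tetramethyl-1,3,2-dioxaborolane
Product: 9 2-[(3S)-3,7-dimethyloct-6-en-1-yn-1-yl]-4,4,5,5-tetramethyl-1,3,2-dioxaborolane, via lithium acetylide 7 (not isolated), via lithium alkynylborate 8 (not isolated)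
Conditions: n-BuLi, THF, −78 °C; 6, −78 °C; HCl·Et2O, −78 °C to rt; filtration and distillation
Reagents that add atoms: none
Why: Standard acetylide borylation: deprotonation, addition to the borate to give ate complex 8, and anhydrous acidolysis that expels isopropoxide. The terminal C–H is far more acidic than the propargylic one, so the stereocentre is untouched, and the non-aqueous isolation avoids hydrolysis of the C(sp)–B bond.

**Step 4**
Reactants: 10 1,4-dichlorobut-2-yne; 11 isopropenylmagnesium bromide (2.3 equiv)
Product: 13 2,5-dimethyl-3,4-dimethylidenehexa-1,5-diene, via allenic chloride 12 (not isolated)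
Conditions: CuBr·SMe2 (10 mol %), THF, −40 °C to rt; pentane extraction, cold distillation over BHT
Reagents that add atoms: none
Why: Copper-catalysed twofold SN2′ substitution: the first alkenylcopper attacks an alkyne carbon and expels the remote chloride to give allene 12; the second attacks the central allene carbon and expels the other chloride. This is the established entry to 2,3-disubstituted buta-1,3-dienes from but-2-yne-1,4-diyl dielectrophiles, here with an alkenyl Grignard reagent. Cross-conjugated polyenes with an even number of alkenes are the less dimerisation-prone members of their family, so 13 should be isolable.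

**Step 5**
Reactants: 13 2,5-dimethyl-3,4-dimethylidenehexa-1,5-diene; 9 2-[(3S)-3,7-dimethyloct-6-en-1-yn-1-yl]-4,4,5,5-tetramethyl-1,3,2-dioxaborolane (2.4 equiv)
Product: 15 2,2′-dimethyl-5,5′-bis[(2S)-6-methylhept-5-en-2-yl]-4,4′-bis(4,4,5,5-tetramethyl-1,3,2-dioxaborolan-2-yl)-1,1′-bi(cyclohexa-1,4-diene), via monoadduct 14 (not isolated)
Conditions: CoBr2(dppe) (10 mol %), Zn powder (20 mol %), ZnI2 (20 mol %), CH2Cl2, rt
Reagents that add atoms: none
Why: Proposed new method: CoBr2(dppe) is reduced by Zn and freed of halide by ZnI2 to a cationic monovalent cobalt centre that binds one s-cis outer diene unit of 13 (C2=C3–C4=C5 in ring numbering) and the alkyne of 9; oxidative cyclisation forms C1–C2 and leaves a trivalent cobalt σ-alkenyl/η3-allyl species, and reductive elimination forms C5–C6, closing ring A as a cyclohexa-1,4-diene in a formal [4+2] (neutral Diels–Alder) mode to give 14. The other isopropenyl-bearing unit of 14 is still a free 1,3-diene and closes ring B with a second molecule of 9 by the same intermolecular [4+2] annulation. The closest known reaction type is the cobalt-catalysed [4+2] cycloaddition of alkynylboronates with simple 2- and 2,3-substituted buta-1,3-dienes; untested are the cross-conjugated tetraene, the twofold use and regiocontrol between a methyl and an alkenyl substituent on the diene. Regiochemistry is expected to follow from two preferences in the oxidative cyclisation: the cobalt–carbon σ-bond is best placed on the boron-bearing carbon (stabilisation by the empty boron p orbital), so the first C–C bond forms at the alkyl-bearing C1, and the allyl fragment keeps conjugation with the alkenyl substituent at C3 only if that first bond is made to the C2 methylene, so that reductive elimination must join the boron-bearing C6 to C5, the methylene beside C4–CH3. Site selectivity for the outer dienes rests on sterics: s-cis binding of the inner diene (C2=C3–C3′=C2′) presses the two isopropenyl groups against each other, whereas an outer diene opposes only a methyl to one alkenyl group; an inner adduct would in any case stop as a mono-boronate separable from 15, and in 14 the semicyclic diene ends in the fully substituted C4 and cannot compete. No stereocentre is formed: the two propargylic centres of 9 take part in no bond change and are carried into 15 unchanged. Should the intrinsic bias be insufficient, the ligand (bisphosphine bite angle, or a pyridine–imine in place of dppe) is the lever, since the ligand class governs regiochemistry in this catalyst family.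

**Step 6**
Reactants: 15 2,2′-dimethyl-5,5′-bis[(2S)-6-methylhept-5-en-2-yl]-4,4′-bis(4,4,5,5-tetramethyl-1,3,2-dioxaborolan-2-yl)-1,1′-bi(cyclohexa-1,4-diene)
Product: 16 2,2′-{2,2′-dimethyl-5,5′-bis[(2S)-6-methylhept-5-en-2-yl]biphenyl-4,4′-diyl}bis(4,4,5,5-tetramethyl-1,3,2-dioxaborolane)
Conditions: DDQ (2.2 equiv), toluene, rt
Reagents that add atoms: none
Why: Dehydrogenative aromatisation by DDQ: hydride is taken from a doubly allylic ring methylene and a proton is lost, with aromatisation as driving force. This should make the ring methylenes far more reactive than the side-chain allylic or tertiary C–H bonds, and the C–B bonds and stereocentres are not affected.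

**Step 7**
Reactants: 16 2,2′-{2,2′-dimethyl-5,5′-bis[(2S)-6-methylhept-5-en-2-yl]biphenyl-4,4′-diyl}bis(4,4,5,5-tetramethyl-1,3,2-dioxaborolane)
Product: 17 2,2′-dimethyl-5,5′-bis[(2S)-6-methylhept-5-en-2-yl]biphenyl-4,4′-diol
Conditions: NaBO3·4H2O (6 equiv), THF/H2O 1:1, rt, under argon; aq NH4Cl
Reagents that add atoms: sodium perborate (used as the tetrahydrate), [Na+].[O-]OB=O
Why: Oxidation of aryl C–B to C–O: hydroperoxide adds to boron, the aryl group shifts from boron to oxygen and the borate ester hydrolyses. Nucleophilic peroxide at mild pH does not epoxidise the trisubstituted alkenes, and exclusion of air should protect the biphenol.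

## Compound list

1 | (S)-citronellal, (3S)-3,7-dimethyloct-6-enal | CC(C)=CCC[C@H](C)CC=O | starting material
2 | (6S)-8,8-dibromo-2,6-dimethyloct-2-ene | CC(C)=CCC[C@H](C)CC(Br)Br | intermediate
3 | (3S)-1-bromo-3,7-dimethylocta-1,6-diene (E/Z mixture) | CC(C)=CCC[C@H](C)C=CBr | intermediate
4 | sodium (3S)-3,7-dimethyloct-6-en-1-yn-1-ide | CC(C)=CCC[C@H](C)C#[C-].[Na+] | intermediate
5 | (3S)-3,7-dimethyloct-6-en-1-yne | CC(C)=CCC[C@H](C)C#C | intermediate
6 | 2-isopropoxy-4,4,5,5-tetramethyl-1,3,2-dioxaborolane | CC(C)OB1OC(C)(C)C(C)(C)O1 | starting material
7 | lithium (3S)-3,7-dimethyloct-6-en-1-yn-1-ide | CC(C)=CCC[C@H](C)C#[C-].[Li+] | intermediate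
8 | lithium [(3S)-3,7-dimethyloct-6-en-1-yn-1-yl](isopropoxy)(pinacolato)borate | CC(C)=CCC[C@H](C)C#C[B-]1(OC(C)C)OC(C)(C)C(C)(C)O1.[Li+] | intermediate
9 | 2-[(3S)-3,7-dimethyloct-6-en-1-yn-1-yl]-4,4,5,5-tetramethyl-1,3,2-dioxaborolane | CC(C)=CCC[C@H](C)C#CB1OC(C)(C)C(C)(C)O1 | intermediate
10 | 1,4-dichlorobut-2-yne | ClCC#CCCl | starting material
11 | isopropenylmagnesium bromide | CC(=C)[Mg]Br | starting material
12 | 3-(chloromethyl)-2-methylpenta-1,3,4-triene | C=C(C)C(CCl)=C=C | intermediate
13 | 2,5-dimethyl-3,4-dimethylidenehexa-1,5-diene | C=C(C)C(=C)C(=C)C(C)=C | intermediate
14 | 2-{5-methyl-4-(3-methylbuta-1,3-dien-2-yl)-2-[(2S)-6-methylhept-5-en-2-yl]cyclohexa-1,4-dien-1-yl}-4,4,5,5-tetramethyl-1,3,2-dioxaborolane | CC(C)=CCC[C@H](C)C1=C(B2OC(C)(C)C(C)(C)O2)CC(C)=C(C1)C(=C)C(C)=C | intermediate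
15 | 2,2′-dimethyl-5,5′-bis[(2S)-6-methylhept-5-en-2-yl]-4,4′-bis(4,4,5,5-tetramethyl-1,3,2-dioxaborolan-2-yl)-1,1′-bi(cyclohexa-1,4-diene) | CC(C)=CCC[C@H](C)C1=C(B2OC(C)(C)C(C)(C)O2)CC(C)=C(C1)C1=C(C)CC(B2OC(C)(C)C(C)(C)O2)=C(C1)[C@@H](C)CCC=C(C)C | intermediate
16 | 2,2′-{2,2′-dimethyl-5,5′-bis[(2S)-6-methylhept-5-en-2-yl]biphenyl-4,4′-diyl}bis(4,4,5,5-tetramethyl-1,3,2-dioxaborolane) | CC(C)=CCC[C@H](C)c1cc(-c2cc([C@@H](C)CCC=C(C)C)c(B3OC(C)(C)C(C)(C)O3)cc2C)c(C)cc1B1OC(C)(C)C(C)(C)O1 | intermediate
17 | 2,2′-dimethyl-5,5′-bis[(2S)-6-methylhept-5-en-2-yl]biphenyl-4,4′-diol | CC(C)=CCC[C@H](C)c1cc(-c2cc([C@@H](C)CCC=C(C)C)c(O)cc2C)c(C)cc1O | target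

## Step count and risks

Total: 7 steps. Longest linear sequence: 6 steps (1, 2, 3, 5, 6, 7); step 4 is a one-step branch.

**Step 5 (key step; the one step beyond known chemistry).** The most likely failure is bond formation in the wrong regiochemical sense in one or both annulations, giving head/tail isomers of 15 that would be hard to separate. The first cycloaddition could also engage the inner diene, and oligomerisation of 13 could compete.

The fallback uses known chemistry, sets out from 9 and returns at 17. Alkynylboronate 9 undergoes the documented cobalt-catalysed [4+2] cycloaddition with commercial isoprene, with the ligand chosen for the isomer in which boron is 1,3 to the methyl. This gives 2-{5-methyl-2-[(2S)-6-methylhept-5-en-2-yl]cyclohexa-1,4-dien-1-yl}-4,4,5,5-tetramethyl-1,3,2-dioxaborolane F1; any regioisomer is removed at this simple mono-boronate stage. DDQ aromatises it to 2-{5-methyl-2-[(2S)-6-methylhept-5-en-2-yl]phenyl}-4,4,5,5-tetramethyl-1,3,2-dioxaborolane F2, and NaBO3·4H2O converts that into (S)-curcuphenol F3. Iodination para to the hydroxyl with I2/morpholine in CH2Cl2 gives 4-iodo-5-methyl-2-[(2S)-6-methylhept-5-en-2-yl]phenol F4; the amine-bound iodine should not add to the alkene, and the position between hydroxyl and methyl is blocked sterically. Borylative homocoupling of F4 (PdCl2(dppf), half an equivalent of B2pin2, K3PO4, dioxane/H2O, 80 °C) then makes the C3–C3′ bond and gives 17.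

**Step 4.** Direct SN2 substitution may compete with SN2′, the sequence may stop at the allene stage, or the volatile tetraene may polymerise or be lost on isolation.

The fallback sets out from 10 and 11 and returns at 13. Compound 10 is isomerised by CuCl-catalysed double 1,3-chloride shift to 2,3-dichlorobuta-1,3-diene F5. F5 is then coupled twice with 11 in a Kumada reaction under NiCl2(dppp) in THF, so the diene core is preformed and only two C(sp2)–C(sp2) couplings remain.

**Step 1.** Free bromine may add to the trisubstituted alkene, or acid may trigger carbonyl-ene cyclisation of the aldehyde onto that alkene.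

The fallback sets out from 1 and returns at 5, bypassing 2 and step 2. Aldehyde 1 is converted in one pot with nonafluorobutanesulfonyl fluoride and a phosphazene base in DMF into (3S)-3,7-dimethylocta-1,6-dien-1-yl nonafluorobutane-1-sulfonate F6. The same base eliminates F6 to alkyne 5, with no halogen or acid present.

**Step 7.** The electron-rich 4,4′-biphenol may be over-oxidised to the diphenoquinone in the basic oxidising medium.

The fallback sets out from 16 and returns at 17. The oxidation is run to full consumption of the C–B bonds without regard to over-oxidation. The crude mixture of 17 and 2,2′-dimethyl-5,5′-bis[(2S)-6-methylhept-5-en-2-yl][1,1′-bi(cyclohexa-2,5-dien-1-ylidene)]-4,4′-dione F7 is then reduced with aqueous Na2S2O4, which returns F7 to 17.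

## Further compounds

F1 | step 5 | 2-{5-methyl-2-[(2S)-6-methylhept-5-en-2-yl]cyclohexa-1,4-dien-1-yl}-4,4,5,5-tetramethyl-1,3,2-dioxaborolane | CC(C)=CCC[C@H](C)C1=C(B2OC(C)(C)C(C)(C)O2)CC(C)=CC1
F2 | step 5 | 2-{5-methyl-2-[(2S)-6-methylhept-5-en-2-yl]phenyl}-4,4,5,5-tetramethyl-1,3,2-dioxaborolane | CC(C)=CCC[C@H](C)c1ccc(C)cc1B1OC(C)(C)C(C)(C)O1
F3 | step 5 | (S)-curcuphenol, 5-methyl-2-[(2S)-6-methylhept-5-en-2-yl]phenol | CC(C)=CCC[C@H](C)c1ccc(C)cc1O
F4 | step 5 | 4-iodo-5-methyl-2-[(2S)-6-methylhept-5-en-2-yl]phenol | CC(C)=CCC[C@H](C)c1cc(I)c(C)cc1O
F5 | step 4 | 2,3-dichlorobuta-1,3-diene | C=C(Cl)C(Cl)=C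
F6 | step 1 | (3S)-3,7-dimethylocta-1,6-dien-1-yl nonafluorobutane-1-sulfonate (E/Z mixture) | CC(C)=CCC[C@H](C)C=COS(=O)(=O)C(F)(F)C(F)(F)C(F)(F)C(F)(F)F
F7 | step 7 | 2,2′-dimethyl-5,5′-bis[(2S)-6-methylhept-5-en-2-yl][1,1′-bi(cyclohexa-2,5-dien-1-ylidene)]-4,4′-dione | CC(C)=CCC[C@H](C)C1=CC(=C2C=C([C@@H](C)CCC=C(C)C)C(=O)C=C2C)C(C)=CC1=O
A1 | alternative 1 | 5,5′-bis[(2S)-but-3-en-2-yl]-4,4′-dimethoxy-2,2′-dimethylbiphenyl | C=C[C@H](C)c1cc(-c2cc([C@@H](C)C=C)c(OC)cc2C)c(C)cc1OC
A2 | alternative 1 | 4,4′-dimethoxy-2,2′-dimethyl-5,5′-divinylbiphenyl | C=Cc1cc(-c2cc(C=C)c(OC)cc2C)c(C)cc1OC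
A3 | alternative 2 | 5,5′-bis[(2S,3E)-5-(benzyloxy)pent-3-en-2-yl]-2,2′-dimethylbiphenyl-4,4′-diol | C(/C=C/[C@H](C)c1cc(-c2cc([C@@H](C)/C=C/COCc3ccccc3)c(O)cc2C)c(C)cc1O)OCc1ccccc1
A4 | alternative 2 | 4,4′-bis{[(2S,3E)-1-(benzyloxy)pent-3-en-2-yl]oxy}-2,2′-dimethylbiphenyl | C/C=C/[C@@H](COCc1ccccc1)Oc1ccc(-c2ccc(O[C@H](COCc3ccccc3)/C=C/C)cc2C)c(C)c1
A5 | alternative 3 | S,S′-diethyl (3S,3′S)-3,3′-(4,4′-dimethoxy-6,6′-dimethylbiphenyl-3,3′-diyl)dibutanethioate | CCSC(=O)C[C@H](C)c1cc(-c2cc([C@@H](C)CC(=O)SCC)c(OC)cc2C)c(C)cc1OC
A6 | alternative 3 | S,S′-diethyl (2E,2′E)-3,3′-(4,4′-dimethoxy-6,6′-dimethylbiphenyl-3,3′-diyl)bis(prop-2-enethioate) | CCSC(=O)/C=C/c1cc(-c2cc(/C=C/C(=O)SCC)c(OC)cc2C)c(C)cc1OC
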